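**Retrosynthetic overview**

1. C20=C21 is cut by an aldol condensation between a C1–C20 α-methyl aldehyde and 4-methoxy-3-methylfuran-2(5H)-one, followed by O-demethylation.
2. C16–C17 is cut by an alkyl–alkyl Negishi coupling of a C5–C16 homoallyl tosylate with the zinc homoenolate of methyl (2R)-3-bromo-2-methylpropanoate, which brings C18.
3. Key step: the C15–C16 bond and the 12Z olefin come from a Still–Wittig [2,3]-sigmatropic rearrangement of the stannylmethyl ether of an isopropenyl carbinol.
4. The carbinol comes from epoxide-to-allylic-alcohol isomerisation of 12,13-epoxydendrolasin, made by copper-catalysed coupling (C5–C6) of 3-furylmethyl Grignard reagent with 6,7-epoxygeranyl chloride (7E bought).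
5. Rings: the furan is bought intact; the butenolide ring is closed on a side branch by lactonisation before the aldol union; no ring is made after that.

Assumption: target numbering is used (furan C1–C4, chain C5–C20, butenolide C21–C24), and furan-3-ylmethanol, geranyl chloride, methyl (2R)-3-bromo-2-methylpropanoate, ethyl 2-methyl-3-oxobutanoate and all reagents (Bu3SnCH2I included) are taken as bought.

**Route**

Step 1
Reactants: 1 furan-3-ylmethanol
Product: 2 3-(chloromethyl)furan
Conditions: SOCl2, pyridine, Et2O, 0 °C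
Reagents that add atoms: thionyl chloride, ClS(Cl)=O
Why: Chlorodehydroxylation through the chlorosulfite ester (SN2 by chloride) works here because pyridine takes up the HCl and spares the acid-labile furan, and the labile chloride is used at once.

Step 2
Reactants: 3 geranyl chloride, (2E)-1-chloro-3,7-dimethylocta-2,6-diene
Product: 4 rac-3-[(3E)-5-chloro-3-methylpent-3-en-1-yl]-2,2-dimethyloxirane (6,7-epoxygeranyl chloride)
Conditions: mCPBA (1.0 equiv), CH2Cl2, −10 °C → 0 °C
Reagents that add atoms: 3-chloroperoxybenzoic acid, OOC(=O)c1cccc(Cl)c1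
Why: Prilezhaev epoxidation picks the electron-rich 6,7-olefin because the 2,3-olefin is deactivated by the allylic chlorine, and the new stereocentre is racemic and is erased in step 6.

Step 3
Reactants: 2 3-(chloromethyl)furan; 4 rac-3-[(3E)-5-chloro-3-methylpent-3-en-1-yl]-2,2-dimethyloxirane
Product: 6 rac-3-[(3E)-6-(3,3-dimethyloxiran-2-yl)-4-methylhex-3-en-1-yl]furan (12,13-epoxydendrolasin), via furan-3-ylmethylmagnesium chloride 5 (not isolated)
Conditions: 2, Mg turnings, THF, 0 °C → rt; then 4, Li2CuCl4 (3 mol %), THF, 0 °C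
Reagents that add atoms: none
Why: Copper-catalysed Kochi-type SN2 coupling of the Grignard reagent at the primary allylic chloride is far faster than opening of the trisubstituted epoxide and keeps the 7E geometry bought with geranyl chloride, as in the known dendrolasin coupling.

Step 4
Reactants: 6 rac-3-[(3E)-6-(3,3-dimethyloxiran-2-yl)-4-methylhex-3-en-1-yl]furan
Product: 7 rac-(6E)-9-(furan-3-yl)-2,6-dimethylnona-1,6-dien-3-ol
Conditions: Et2Al(TMP) (TMP = 2,2,6,6-tetramethylpiperidide; 2.5 equiv, made from 2,2,6,6-tetramethylpiperidine, n-BuLi and Et2AlCl), toluene, 0 °C; then aq. KNaC4H4O6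
Reagents that add atoms: none
Why: In this Yamamoto epoxide-to-allylic-alcohol isomerisation the aluminium amide binds the epoxide oxygen and removes a methyl proton on the more substituted carbon in a cyclic syn elimination, which gives the isopropenyl carbinol regioselectively under basic conditions that do not start a cationic cyclisation onto the olefin or the furan, and the racemic carbinol centre is erased in step 6.

Step 5
Reactants: 7 rac-(6E)-9-(furan-3-yl)-2,6-dimethylnona-1,6-dien-3-ol
Product: 8 rac-tributyl({[(6E)-9-(furan-3-yl)-2,6-dimethylnona-1,6-dien-3-yl]oxy}methyl)stannane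
Conditions: KH, THF, 0 °C → rt; then Bu3SnCH2I
Reagents that add atoms: tributyl(iodomethyl)stannane, CCCC[Sn](CCCC)(CCCC)CI
Why: Williamson etherification of the potassium alkoxide with the reactive primary iodide installs the latent α-alkoxy carbanion needed for the rearrangement.

Step 6
Reactants: 8 rac-tributyl({[(6E)-9-(furan-3-yl)-2,6-dimethylnona-1,6-dien-3-yl]oxy}methyl)stannane
Product: 11 (3Z,7E)-10-(furan-3-yl)-3,7-dimethyldeca-3,7-dien-1-yl 4-methylbenzenesulfonate, via lithiomethyl ether 9 (not isolated), via lithium homoallyl alkoxide 10 (not isolated)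
Conditions: n-BuLi, THF, −78 °C; then TsCl, −78 °C → rt
Reagents that add atoms: 4-methylbenzenesulfonyl chloride, Cc1ccc(cc1)S(Cl)(=O)=O
Why: Tin–lithium exchange (much faster than furan lithiation at −78 °C) triggers the Still–Wittig [2,3]-sigmatropic rearrangement, which forms the C15–C16 bond through an envelope transition state with the C11 chain pseudoaxial to avoid the 2-methyl group and so gives the 12Z trisubstituted olefin (about 95:5 for such 2-methylallyl systems), and the lithium alkoxide is sulfonylated in the same flask.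

Step 7
Reactants: 11 (3Z,7E)-10-(furan-3-yl)-3,7-dimethyldeca-3,7-dien-1-yl 4-methylbenzenesulfonate; 12 methyl (2R)-3-bromo-2-methylpropanoate
Product: 14 methyl (2S,6Z,10E)-13-(furan-3-yl)-2,6,10-trimethyltrideca-6,10-dienoate, via zinc homoenolate 13 (not isolated)
Conditions: 12, Zn dust, I2 (5 mol %), DMA, 70 °C; then 11, Pd2(dba)3 (2 mol %), P(c-C5H9)3 (8 mol %), N-methylimidazole, THF/NMP, 80 °C
Reagents that add atoms: none
Why: This Negishi alkyl–alkyl cross-coupling under Fu-type conditions joins C16 to C17 because the bulky electron-rich trialkylphosphine on zerovalent palladium allows oxidative addition of the primary tosylate and outruns β-hydride elimination, and C18 is bought with 12 and is untouched since it is not the metal-bearing carbon (the descriptor changes from R to S only through the priority rules).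

Step 8
Reactants: 14 methyl (2S,6Z,10E)-13-(furan-3-yl)-2,6,10-trimethyltrideca-6,10-dienoate
Product: 15 (2S,6Z,10E)-13-(furan-3-yl)-2,6,10-trimethyltrideca-6,10-dienal
Conditions: i-Bu2AlH (1.1 equiv), CH2Cl2, −78 °C; then aq. KNaC4H4O6
Reagents that add atoms: none
Why: Partial ester reduction stops at the aldehyde because the tetrahedral aluminium hemiacetal is stable at −78 °C, and the non-basic conditions keep the α-stereocentre, with the aldehyde used crude at once.

Step 9
Reactants: 16 ethyl 2-methyl-3-oxobutanoate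
Product: 18 4-hydroxy-3-methylfuran-2(5H)-one (3-methyltetronic acid), via ethyl 4-bromo-2-methyl-3-oxobutanoate 17 (not isolated)
Conditions: Br2, CHCl3, 0 °C → rt; then neat, 100 °C
Reagents that add atoms: none
Why: Bromination followed by HBr-mediated migration of bromine to the γ-position gives the 4-bromo keto ester, whose ester carbonyl oxygen displaces bromide on heating (lactonisation with loss of bromoethane) to close the tetronic acid ring.

Step 10
Reactants: 18 4-hydroxy-3-methylfuran-2(5H)-one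
Product: 19 4-methoxy-3-methylfuran-2(5H)-one
Conditions: Me2SO4, K2CO3, acetone, reflux
Reagents that add atoms: dimethyl sulfate, COS(=O)(=O)OC
Why: O-alkylation of the tetronate anion (a vinylogous carboxylate) by the hard electrophile gives the 4-methyl ether, which masks the acidic OH for the aldol step.

Step 11
Reactants: 15 (2S,6Z,10E)-13-(furan-3-yl)-2,6,10-trimethyltrideca-6,10-dienal; 19 4-methoxy-3-methylfuran-2(5H)-one
Product: 23 (5Z)-5-[(2S,6Z,10E)-13-(furan-3-yl)-2,6,10-trimethyltrideca-6,10-dien-1-ylidene]-4-methoxy-3-methylfuran-2(5H)-one, via lithium furanolate 20 (not isolated), via lithium aldolate 21 (not isolated), via aldol mesylate 22 (not isolated)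
Conditions: 19, LiN(i-Pr)2, THF, −78 °C; then 15, −78 °C; then MsCl, −78 °C → 0 °C; then DBU, rt
Reagents that add atoms: none
Why: Vinylogous aldol addition of the C5-lithiated tetronate (an aromatic 2-furanolate) to the aldehyde at −78 °C is faster than aldehyde enolisation, and mesylation followed by DBU-promoted E1cB elimination gives the thermodynamically preferred 20Z alkylidene (chain syn to the ring oxygen and away from the 4-methoxy group) without touching C18.

Step 12
Reactants: 23 (5Z)-5-[(2S,6Z,10E)-13-(furan-3-yl)-2,6,10-trimethyltrideca-6,10-dien-1-ylidene]-4-methoxy-3-methylfuran-2(5H)-one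
Product: 24 (5Z)-5-[(2S,6Z,10E)-13-(furan-3-yl)-2,6,10-trimethyltrideca-6,10-dien-1-ylidene]-4-hydroxy-3-methylfuran-2(5H)-one (target)
Conditions: NaSEt, DMF, rt → 50 °C; then 1 M HCl to pH 3, 0 °C
Reagents that add atoms: none
Why: The soft thiolate cleaves the methyl vinylogous carbonate by SN2 attack at the methyl carbon with the tetronate anion as leaving group, and cold dilute acid then frees the tetronic acid without harming the furan, the olefins or C18.

**Compound list**

1 | furan-3-ylmethanol | OCc1ccoc1 | starting material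
2 | 3-(chloromethyl)furan | ClCc1ccoc1 | intermediate
3 | geranyl chloride, (2E)-1-chloro-3,7-dimethylocta-2,6-diene | CC(C)=CCC/C(C)=C/CCl | starting material
4 | rac-3-[(3E)-5-chloro-3-methylpent-3-en-1-yl]-2,2-dimethyloxirane | CC1(C)OC1CC/C(C)=C/CCl | intermediate
5 | furan-3-ylmethylmagnesium chloride (formed in the flask) | Cl[Mg]Cc1ccoc1 | intermediate
6 | rac-3-[(3E)-6-(3,3-dimethyloxiran-2-yl)-4-methylhex-3-en-1-yl]furan | CC1(C)OC1CC/C(C)=C/CCc2ccoc2 | intermediate
7 | rac-(6E)-9-(furan-3-yl)-2,6-dimethylnona-1,6-dien-3-ol | C=C(C)C(O)CC/C(C)=C/CCc1ccoc1 | intermediate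
8 | rac-tributyl({[(6E)-9-(furan-3-yl)-2,6-dimethylnona-1,6-dien-3-yl]oxy}methyl)stannane | CCCC[Sn](CCCC)(CCCC)COC(CC/C(C)=C/CCc1ccoc1)C(C)=C | intermediate
9 | rac-({[(6E)-9-(furan-3-yl)-2,6-dimethylnona-1,6-dien-3-yl]oxy}methyl)lithium (formed in the flask) | [Li]COC(CC/C(C)=C/CCc1ccoc1)C(C)=C | intermediate
10 | lithium (3Z,7E)-10-(furan-3-yl)-3,7-dimethyldeca-3,7-dien-1-olate (formed in the flask) | [Li+].[O-]CC/C(C)=C\CC/C(C)=C/CCc1ccoc1 | intermediate
11 | (3Z,7E)-10-(furan-3-yl)-3,7-dimethyldeca-3,7-dien-1-yl 4-methylbenzenesulfonate | Cc1ccc(cc1)S(=O)(=O)OCC/C(C)=C\CC/C(C)=C/CCc2ccoc2 | intermediate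
12 | methyl (2R)-3-bromo-2-methylpropanoate | COC(=O)[C@@H](C)CBr | starting material
13 | bromo[(2R)-3-methoxy-2-methyl-3-oxopropyl]zinc (formed in the flask) | COC(=O)[C@@H](C)C[Zn]Br | intermediate
14 | methyl (2S,6Z,10E)-13-(furan-3-yl)-2,6,10-trimethyltrideca-6,10-dienoate | COC(=O)[C@@H](C)CCC/C(C)=C\CC/C(C)=C/CCc1ccoc1 | intermediate
15 | (2S,6Z,10E)-13-(furan-3-yl)-2,6,10-trimethyltrideca-6,10-dienal | O=C[C@@H](C)CCC/C(C)=C\CC/C(C)=C/CCc1ccoc1 | intermediate
16 | ethyl 2-methyl-3-oxobutanoate | CCOC(=O)C(C)C(C)=O | starting material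
17 | ethyl 4-bromo-2-methyl-3-oxobutanoate (formed in the flask) | CCOC(=O)C(C)C(=O)CBr | intermediate
18 | 4-hydroxy-3-methylfuran-2(5H)-one | CC1=C(O)COC1=O | intermediate
19 | 4-methoxy-3-methylfuran-2(5H)-one | COC1=C(C)C(=O)OC1 | intermediate
20 | lithium 4-methoxy-3-methylfuran-2-olate (formed in the flask) | [Li+].[O-]c1occ(OC)c1C | intermediate
21 | lithium (2S,6Z,10E)-13-(furan-3-yl)-1-(3-methoxy-4-methyl-5-oxo-2,5-dihydrofuran-2-yl)-2,6,10-trimethyltrideca-6,10-dien-1-olate, mixture of diastereomers at C1 and at the ring carbon (formed in the flask) | [Li+].[O-]C([C@@H](C)CCC/C(C)=C\CC/C(C)=C/CCc1ccoc1)C1OC(=O)C(C)=C1OC | intermediate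
22 | (2S,6Z,10E)-13-(furan-3-yl)-1-(3-methoxy-4-methyl-5-oxo-2,5-dihydrofuran-2-yl)-2,6,10-trimethyltrideca-6,10-dien-1-yl methanesulfonate, mixture of diastereomers (formed in the flask) | CS(=O)(=O)OC([C@@H](C)CCC/C(C)=C\CC/C(C)=C/CCc1ccoc1)C1OC(=O)C(C)=C1OC | intermediate
23 | (5Z)-5-[(2S,6Z,10E)-13-(furan-3-yl)-2,6,10-trimethyltrideca-6,10-dien-1-ylidene]-4-methoxy-3-methylfuran-2(5H)-one | CC1=C(OC)/C(=C/[C@@H](C)CCC/C(C)=C\CC/C(C)=C/CCc2ccoc2)OC1=O | intermediate
24 | (5Z)-5-[(2S,6Z,10E)-13-(furan-3-yl)-2,6,10-trimethyltrideca-6,10-dien-1-ylidene]-4-hydroxy-3-methylfuran-2(5H)-one | CC1=C(O)/C(=C/[C@@H](C)CCC/C(C)=C\CC/C(C)=C/CCc2ccoc2)OC1=O | target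

**Step count and risks**

Total step count: 12. Longest linear sequence: 9 steps (3 → 4 → 6 → 7 → 8 → 11 → 14 → 15 → 23 → 24; steps 2–8, 11 and 12).

Most likely to fail, step 6 (Still–Wittig rearrangement with tosylation in the same flask). The risks are a Z:E ratio below about 95:5, a competing [1,2]-shift and loss of material in the in-flask sulfonylation. The fallback sets out from 6 and comes back at 11, and builds the Z olefin by a Still–Gennari olefination instead of a rearrangement. H5IO6 (THF/Et2O, 0 °C) cleaves epoxide 6 to (4E)-7-(furan-3-yl)-4-methylhept-4-enal F1. Methyl 2-[bis(2,2,2-trifluoroethoxy)phosphoryl]propanoate with KN(SiMe3)2 and 18-crown-6 (THF, −78 °C) then gives methyl (2Z,6E)-9-(furan-3-yl)-2,6-dimethylnona-2,6-dienoate F2. i-Bu2AlH reduces it to (2Z,6E)-9-(furan-3-yl)-2,6-dimethylnona-2,6-dien-1-ol F3, and CBr4/PPh3 gives 3-[(3E,7Z)-9-bromo-4,8-dimethylnona-3,7-dien-1-yl]furan F4. Li2CuCl4-catalysed coupling with (i-PrO)Me2SiCH2MgCl adds C16 as [(3Z,7E)-10-(furan-3-yl)-3,7-dimethyldeca-3,7-dien-1-yl](dimethyl)(propan-2-yloxy)silane F5. Tamao oxidation (H2O2, KF, KHCO3, THF/MeOH) gives (3Z,7E)-10-(furan-3-yl)-3,7-dimethyldeca-3,7-dien-1-ol F6, and TsCl/pyridine gives 11.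

Most likely to fail, step 7 (alkyl–alkyl Negishi coupling). The risks are slow transmetalation of the chelated zinc homoenolate and β-hydride elimination or isomerisation of the homoallyl palladium species. The fallback sets out from 11 and comes back at 15, and uses a copper-catalysed Grignard–tosylate coupling with the C20 oxygen carried as a silyl ether. Bought (2R)-3-bromo-2-methylpropan-1-ol is silylated (t-BuMe2SiCl, imidazole) to tert-butyl{[(2R)-3-bromo-2-methylpropyl]oxy}dimethylsilane F7. Mg in THF turns it into bromo[(2R)-3-{[tert-butyl(dimethyl)silyl]oxy}-2-methylpropyl]magnesium F8. Li2CuCl4-catalysed coupling with 11 (THF, −20 °C → rt) gives tert-butyl{[(2S,6Z,10E)-13-(furan-3-yl)-2,6,10-trimethyltrideca-6,10-dien-1-yl]oxy}dimethylsilane F9. Bu4NF gives (2S,6Z,10E)-13-(furan-3-yl)-2,6,10-trimethyltrideca-6,10-dien-1-ol F10, and Dess–Martin periodinane with NaHCO3 gives 15.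

Most likely to fail, step 11 (aldol, mesylation and elimination in one flask). The risks are partial epimerisation of the α-methyl aldehyde by the basic furanolate, retro-aldol before mesylation and an E/Z mixture. The fallback sets out from 19 and comes back at 23, and replaces the lithium aldol by a Lewis-acid vinylogous Mukaiyama aldol with no base present. Treatment of 19 with t-BuMe2SiOSO2CF3 and Et3N gives tert-butyl[(4-methoxy-3-methylfuran-2-yl)oxy]dimethylsilane F11. BF3·OEt2 (CH2Cl2, −78 °C) joins it to 15 to give 5-[(2S,6Z,10E)-13-(furan-3-yl)-1-hydroxy-2,6,10-trimethyltrideca-6,10-dien-1-yl]-4-methoxy-3-methylfuran-2(5H)-one F12. This aldol is isolated, mesylated (MsCl, Et3N, giving 22) and eliminated with DBU to 23.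

**Further compounds**

F1 | step 6 | (4E)-7-(furan-3-yl)-4-methylhept-4-enal | O=CCC/C(C)=C/CCc1ccoc1
F2 | step 6 | methyl (2Z,6E)-9-(furan-3-yl)-2,6-dimethylnona-2,6-dienoate | COC(=O)/C(C)=C\CC/C(C)=C/CCc1ccoc1
F3 | step 6 | (2Z,6E)-9-(furan-3-yl)-2,6-dimethylnona-2,6-dien-1-ol | OC/C(C)=C\CC/C(C)=C/CCc1ccoc1
F4 | step 6 | 3-[(3E,7Z)-9-bromo-4,8-dimethylnona-3,7-dien-1-yl]furan | BrC/C(C)=C\CC/C(C)=C/CCc1ccoc1
F5 | step 6 | [(3Z,7E)-10-(furan-3-yl)-3,7-dimethyldeca-3,7-dien-1-yl](dimethyl)(propan-2-yloxy)silane | CC(C)O[Si](C)(C)CC/C(C)=C\CC/C(C)=C/CCc1ccoc1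
F6 | step 6 | (3Z,7E)-10-(furan-3-yl)-3,7-dimethyldeca-3,7-dien-1-ol | OCC/C(C)=C\CC/C(C)=C/CCc1ccoc1
F7 | step 7 | tert-butyl{[(2R)-3-bromo-2-methylpropyl]oxy}dimethylsilane | CC(C)(C)[Si](C)(C)OC[C@@H](C)CBr
F8 | step 7 | bromo[(2R)-3-{[tert-butyl(dimethyl)silyl]oxy}-2-methylpropyl]magnesium | CC(C)(C)[Si](C)(C)OC[C@@H](C)C[Mg]Br
F9 | step 7 | tert-butyl{[(2S,6Z,10E)-13-(furan-3-yl)-2,6,10-trimethyltrideca-6,10-dien-1-yl]oxy}dimethylsilane | CC(C)(C)[Si](C)(C)OC[C@@H](C)CCC/C(C)=C\CC/C(C)=C/CCc1ccoc1
F10 | step 7 | (2S,6Z,10E)-13-(furan-3-yl)-2,6,10-trimethyltrideca-6,10-dien-1-ol | OC[C@@H](C)CCC/C(C)=C\CC/C(C)=C/CCc1ccoc1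
F11 | step 11 | tert-butyl[(4-methoxy-3-methylfuran-2-yl)oxy]dimethylsilane | COc1coc(O[Si](C)(C)C(C)(C)C)c1C
F12 | step 11 | 5-[(2S,6Z,10E)-13-(furan-3-yl)-1-hydroxy-2,6,10-trimethyltrideca-6,10-dien-1-yl]-4-methoxy-3-methylfuran-2(5H)-one | COC1=C(C)C(=O)OC1C(O)[C@@H](C)CCC/C(C)=C\CC/C(C)=C/CCc2ccoc2
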